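Jb rose at about the same pace in the west run, 1.51 mM min⁻¹, as in the north-east run, 1.60 mM min⁻¹, although their charges were 20 mM and 30 mM of Jd and their temperatures differed.

| flask | Jd | temperature | remark | time |
|---|---|---|---|---|
| west | 20 mM | 80 °C | the very flask that is asked about, followed so far |  |
| north-east | 30 mM | 75 °C | run made earlier |  |
| flask | 20 mM | 80 °C |  | 25 min |

| run | time / min | Jb / % |
|---|---|---|
| west | 0.833 | 5.1 |
| west | 2.50 | 17.7 |
| west | 4.00 | 25.6 |
| west | 6.00 | 33.4 |
| west | 10.0 | 43.6 |
| west | 12.0 | 47.2 |
| west | 15.0 | 49.0 |
| north-east | 0.333 | 0.5 |
| north-east | 0.667 | 2.7 |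
| north-east | 1.00 | 4.8 |
| north-east | 1.33 | 6.7 |
| north-east | 2.00 | 9.8 |
| north-east | 2.50 | 11.1 |

(readings scatter by 0.5 percentage points)

* Jb, in percent of the Jd first charged, at 25 min
* what to do for the largest gain in Jb; "none" if nothing gains more than 2 percentage points (amber / ochre / grey / none)
* Jb present, with what was taken out counted in, in percent of the Jd first charged, after ochre
* Jb present, with what was taken out counted in, in percent of the Jd first charged, after grey

- Jd is a solid; its amount is given per volume of the solution
- what is taken out of Jb is counted as made
- at the start none of Jd is in solution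

- amber: at 25 min take out 90% of the Jb then present, then wait 8.0 min
- ochre: at 25 min raise the temperature by 10 K, then wait 8.0 min
- grey: change nothing and wait 8.0 min more

The west run is this flask, followed so far. I took its early rise for a feed from the solid, zero-order in the charge, though that was an assumption, since the two runs differ in temperature as well. So I reckoned a rough feed time, as if the whole charge passed into Jb: the charge divided by the early rise of cJb, 13.2 min.

Was the flask still being fed at 25 min? That time is about twice the feed time, so I expected no further climb. The last two readings agree: cJb rose by 0.120 mM min⁻¹. I committed to about 49.0% now, and to no useful gain from grey.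

Then where was the rest? About half of the charge was not read as Jb. I took the flat stretch for a balance between Jb and something unread. Taking out 90% of Jb should then let it refill, so I chose amber. The north-east run stopped at 11.1%, too early to show which way heat moves the balance, so I gave ochre no figure.

The forecast, higher than mine on now, gave 52%, 52.5% after grey and 58% after ochre, and chose amber, saying “a true ceiling looks likely, most plausibly reversibility”.

The flask gave 47.9% now and 47.9% after grey. Ochre gave 44.0%, a change of −3.9 percentage points. Amber gained 22 points, and amber was the best choice.

    Ja ⇌ Jb (K = 0.980, k = 0.0880 s⁻¹, Ea = 84.0 kJ mol⁻¹, ΔH = −21.0 kJ mol⁻¹)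
    Jb ⇌ Jc (K = 0.0670, k = 5.20 × 10⁻⁴ s⁻¹, Ea = 111 kJ mol⁻¹, ΔH = −79.0 kJ mol⁻¹)
    Jd ⇌ Ja, rate k3*(cs3 - [Ja]) while solid is left; crystals form when [Ja] > cs3 (solubility = 12.0 mM, k = 0.00490 s⁻¹)
    (constants at 80 °C)

In this flask Jd stood at 0% by 12.5 min, inside the feed time, and Ja then held 49.0%. For a neighbouring flask charged with 50 mM of Jd, the same early rise gives a reckoned feed time of 33.1 min, longer than 25 min. At 25.0 min that neighbour had Jb at 22.8% and still held 52.4% of its charge as Jd.

The readings come from a simulation for substances that don't exist; noise was put on by code.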